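**Plan**

- Locants follow the target: C1 (CH–OAc), C2 (CH2), C3 (C–CH3), C4 (CH–OH), C5 (CH2), C6 (=C–CH3), C7 (=CH), C8 (CH–O-aroyl), C9 (ring-fusion CH), C10 (C(OH)–i-Pr); α is the face of the C3 methyl and H9, β the opposite face.
- Retrosynthesis: the C8 and C1 ester C–O bonds and the silyl ethers are cut first; the cis C1/C10 diol goes back to a C1=C10 alkene, and the C6=C7 alkene with the C8 carbinol to a C8 ketone; C2–C3 and C9–C10 are then cut in one operation; last come the C3=C9 alkene (metathesis) and the C8–vinyl and C4–isopropenyl bonds, back to a 3-methylglutarate.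
- Enabling feature: the five-membered ring C1–C2–C3–C9–C10 is a three-carbon unit C2–C1–C10 (isopropyl on C10) laid over the C3–C9 edge of the seven-membered ring C3–C9, whose C8 can be a ketone and whose C3 bears a methyl; that is a 3-methylcyclohept-2-enone (C8=O, C9=C3) joined to a 1-isopropyl-1-silylallene.
- Forward order: the C4–C8 chain is extended at both ends and closed to the seven-membered enone; the five-membered ring is annulated in one step; desilylation, dihydroxylation, dehydrogenation, reduction and two acylations finish the synthesis.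
- Stereochemistry: C4 from a CBS reduction; C3 from attack anti to the C4 silyl ether; C9 from the enforced cis ring closure; C1 and C10 from osmylation of the convex α face; C8 from hydride addition to the convex face; the temporary C6 centre from methyl hydrogen (R)-3-methylglutarate.

Key step: step 10

Remark: methyl hydrogen (R)-3-methylglutarate (1) is assumed to be purchasable in enantiopure form; C6 becomes trigonal in step 14, so the optical purity of the target rests on C4 alone.

**Route**

Step 1
Reactants: 1 methyl hydrogen (R)-3-methylglutarate; 2 N,O-dimethylhydroxylamine hydrochloride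
Product: 3 (3S)-5-[methoxy(methyl)amino]-3-methyl-5-oxopentanoic acid
Conditions: LiN(SiMe3)2 (3.2 equiv), THF, –20 to 0 °C; aq. HCl work-up
Reagents that add atoms: N,O-dimethylhydroxylamine hydrochloride (2), CNOC.Cl
Why: Aminolysis of the methyl ester by LiN(OMe)Me (Weinreb amide formation from an ester) leaves the acid alone because it is present as the inert carboxylate RCO2Li; the stereocentre is untouched and its descriptor changes only through the priority switch.

Step 2
Reactants: 3 (3S)-5-[methoxy(methyl)amino]-3-methyl-5-oxopentanoic acid; 4 isopropenylmagnesium bromide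
Product: 5 (3S)-3,6-dimethyl-5-oxohept-6-enoic acid
Conditions: 4 (2.3 equiv), THF, –20 to 0 °C; cold 1 M HCl quench
Reagents that add atoms: isopropenylmagnesium bromide (4), CC(=C)[Mg]Br
Why: Grignard addition to a Weinreb amide stops at the ketone through the chelated tetrahedral intermediate, the first equivalent only forming the carboxylate RCO2MgBr.

Step 3
Reactants: 5 (3S)-3,6-dimethyl-5-oxohept-6-enoic acid; 2 N,O-dimethylhydroxylamine hydrochloride
Product: 6 (3S)-N-methoxy-N,3,6-trimethyl-5-oxohept-6-enamide
Conditions: EDC·HCl, N-methylmorpholine, CH2Cl2, 0 °C to rt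
Reagents that add atoms: N,O-dimethylhydroxylamine hydrochloride (2), CNOC.Cl
Why: Carbodiimide-mediated amide coupling turns the acid into the Weinreb amide that later takes the vinyl group; the α-substituted enone is a poor Michael acceptor for the weakly nucleophilic amine.

Step 4
Reactants: 6 (3S)-N-methoxy-N,3,6-trimethyl-5-oxohept-6-enamide
Product: 7 (3S,5S)-5-hydroxy-N-methoxy-N,3,6-trimethylhept-6-enamide
Conditions: (R)-2-methyl-CBS-oxazaborolidine (20 mol%), catecholborane, toluene, –78 °C
Reagents that add atoms: none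
Why: Corey–Bakshi–Shibata reduction with the isopropenyl group as the large substituent should deliver hydride under reagent control to the (S)-carbinol (the future C4); catecholborane at low temperature spares the alkene and the Weinreb amide.

Step 5
Reactants: 7 (3S,5S)-5-hydroxy-N-methoxy-N,3,6-trimethylhept-6-enamide; 8 triisopropylsilyl trifluoromethanesulfonate
Product: 9 (3S,5S)-N-methoxy-N,3,6-trimethyl-5-[(triisopropylsilyl)oxy]hept-6-enamide
Conditions: 2,6-lutidine, CH2Cl2, –78 to 0 °C
Reagents that add atoms: triisopropylsilyl trifluoromethanesulfonate (8), CC(C)[Si](OS(=O)(=O)C(F)(F)F)(C(C)C)C(C)C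
Why: Silyl triflate/2,6-lutidine silylation protects the secondary allylic alcohol before it can lactonise onto the amide and installs the bulky group that later controls the C3 face.

Step 6
Reactants: 9 (3S,5S)-N-methoxy-N,3,6-trimethyl-5-[(triisopropylsilyl)oxy]hept-6-enamide; 10 vinylmagnesium bromide
Product: 11 (5S,7S)-5,8-dimethyl-7-[(triisopropylsilyl)oxy]nona-1,8-dien-3-one
Conditions: THF, –20 to 0 °C; inverse quench into cold 1 M HCl
Reagents that add atoms: vinylmagnesium bromide (10), C=C[Mg]Br
Why: Grignard addition to the Weinreb amide gives the vinyl ketone without over-addition, and the acidic inverse quench keeps the released amine from adding to the enone.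

Step 7
Reactants: 11 (5S,7S)-5,8-dimethyl-7-[(triisopropylsilyl)oxy]nona-1,8-dien-3-one
Product: 12 (4S,6S)-3,6-dimethyl-4-[(triisopropylsilyl)oxy]cyclohept-2-en-1-one
Conditions: second-generation Grubbs catalyst RuCl2(=CHPh)(H2IMes)(PCy3) (5 mol%), CH2Cl2 (5 mM), 40 °C
Reagents that add atoms: none
Why: Ring-closing olefin metathesis between the vinyl ketone and the 1,1-disubstituted alkene closes the seven-membered ring as the trisubstituted enone (C9=C3) with loss of ethene; both stereocentres are remote from the reacting carbons.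

Step 8
Reactants: 13 3-(trimethylsilyl)prop-2-yn-1-ol; 14 methanesulfonyl chloride
Product: 15 3-(trimethylsilyl)prop-2-yn-1-yl methanesulfonate
Conditions: Et3N, CH2Cl2, 0 °C
Reagents that add atoms: methanesulfonyl chloride (14), CS(=O)(=O)Cl
Why: Standard sulfonylation of a primary propargylic alcohol provides the leaving group for allene formation.

Step 9
Reactants: 15 3-(trimethylsilyl)prop-2-yn-1-yl methanesulfonate; 16 isopropylmagnesium chloride
Product: 17 trimethyl(4-methylpenta-1,2-dien-3-yl)silane
Conditions: CuBr, LiBr, THF, –78 °C to rt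
Reagents that add atoms: isopropylmagnesium chloride (16), CC(C)[Mg]Cl
Why: Copper-mediated SN2' substitution of the propargylic mesylate, the usual entry to 1-alkyl-1-(trimethylsilyl)allenes, places the isopropyl group on the silicon-bearing carbon.

Step 10
Reactants: 12 (4S,6S)-3,6-dimethyl-4-[(triisopropylsilyl)oxy]cyclohept-2-en-1-one; 17 trimethyl(4-methylpenta-1,2-dien-3-yl)silane
Product: 18 cis-fused vinylsilane ketone (C8 ketone; C1(SiMe3)=C10(i-Pr) cyclopentene; 3α-CH3; 9α-H; 4α-OTIPS; 6β-CH3)
Conditions: TiCl4 (1.5 equiv), 17 (2 equiv), CH2Cl2, –78 °C (warming to –40 °C if needed)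
Reagents that add atoms: allenylsilane 17, C=C=C(C(C)C)[Si](C)(C)C
Why: TiCl4 binds the C8 carbonyl, the CH2 terminus of the allene adds to C3 to give a vinyl cation stabilised by the adjacent C–Si bond, a 1,2-shift of silicon moves the charge to the isopropyl-bearing carbon, and the trichlorotitanium enolate captures it at C9 (Danheiser (trimethylsilyl)cyclopentene annulation of an enone). The five-membered ring closes by C9–C10 bond formation onto the digonal cationic carbon with the new C1=C10 double bond inside the ring (5-endo closure, a formal (3+2) annulation). C3 is set by the C4 silyl ether: 1,2-allylic strain with the C3 methyl holds the OTIPS group pseudoaxial on the α face, so the allene enters from the β face and the methyl ends cis to O4. C9 follows from the tether, because the chain on C3 can reach the enolate carbon only on its own face, which makes the fusion cis. The step needs attack through the allene CH2 terminus (secured by the β-silicon effect), ring closure ahead of silyl loss to an alkyne (favoured by the 1-alkyl substituent) and β-face selectivity (secured by the pseudoaxial OTIPS and the equatorial C6 methyl of the trans isomer).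

Step 11
Reactants: 18 cis-fused vinylsilane ketone
Product: 19 cis-fused cyclopentene ketone (C1H=C10(i-Pr); C8 ketone; 3α-CH3; 9α-H; 4α-OTIPS; 6β-CH3)
Conditions: CF3CO2H, CH2Cl2, 0 °C, short contact; NaHCO3 quench
Reagents that add atoms: none
Why: Protodesilylation of a vinylsilane (ipso protonation at C1 gives the β-silyl tertiary cation at C10, which loses silicon) restores the C1=C10 alkene in place without touching C9 if the acid contact is brief.

Step 12
Reactants: 19 cis-fused cyclopentene ketone
Product: 20 diol ketone (1α,10α-dihydroxy; 10β-isopropyl; C8 ketone; 4α-OTIPS; 6β-CH3)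
Conditions: OsO4 (5 mol%), NMO, acetone/H2O, rt
Reagents that add atoms: OsO4 (catalytic), O=[Os](=O)(=O)=O; N-methylmorpholine N-oxide, C[N+]1([O-])CCOCC1; water, O
Why: Upjohn dihydroxylation should occur on the convex α face of the cis-fused cyclopentene, anti to the allylic C9–C8 bond and the seven-membered ring, which sets the 1α and 10α hydroxyls cis to H9 and the C3 methyl.

Step 13
Reactants: 20 diol ketone; 21 2-methoxypropene
Product: 22 acetonide ketone (1α,10α-O-isopropylidene acetal of 20)
Conditions: PPTS (cat.), CH2Cl2, 0 °C to rt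
Reagents that add atoms: 2-methoxypropene (21), COC(C)=C
Why: Acid-catalysed acetal formation ties up the cis-diol so that neither an acidic hydroxyl nor a free β-hydroxy ketone (retro-aldol) meets the strong base of the next step.

Step 14
Reactants: 22 acetonide ketone
Product: 24 acetonide enone (C6=C7 alkene conjugated to the C8 ketone; 1α/10α-O-isopropylidene; 4α-OTIPS), via trimethylsilyl enol ether 23 (not isolated)
Conditions: LiN(i-Pr)2, Me3SiCl, THF, –78 °C; then Pd(OAc)2 (1.1 equiv), MeCN, rt
Reagents that add atoms: none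
Why: Kinetic deprotonation takes the C7 methylene (C9–H lies between two quaternary carbons), and Saegusa–Ito oxidation of the silyl enol ether with palladium diacetate gives the enone by syn β-hydride elimination of the α-face C6–H from the C7–Pd(OAc) intermediate; C10 has no hydrogen, so no other enone can form.

Step 15
Reactants: 24 acetonide enone
Product: 25 diol enone (1α,10α-dihydroxy; C6=C7; C8 ketone; 4α-OTIPS)
Conditions: AcOH/H2O (4:1), 45 °C
Reagents that add atoms: none
Why: Mild aqueous acid hydrolyses the isopropylidene acetal, while the secondary TIPS ether and the enone tolerate these conditions.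

Step 16
Reactants: 25 diol enone; 26 acetic anhydride
Product: 27 acetate enone (1α-acetoxy; 10α-hydroxy; C6=C7; C8 ketone; 4α-OTIPS)
Conditions: pyridine, DMAP (cat.), CH2Cl2, 0 °C to rt
Reagents that add atoms: acetic anhydride (26), CC(=O)OC(C)=O
Why: DMAP-catalysed acetylation distinguishes the secondary C1 hydroxyl from the tertiary C10 hydroxyl, and the amine bases are too weak to trigger retro-aldol cleavage.

Step 17
Reactants: 27 acetate enone
Product: 28 allylic alcohol (1α-acetoxy; 8β,10α-dihydroxy; C6=C7; 4α-OTIPS)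
Conditions: NaBH4, CeCl3·7H2O, MeOH, –78 °C
Reagents that add atoms: none
Why: Luche reduction gives 1,2-addition to the enone, and hydride should enter from the convex α face, away from the five-membered ring and its β-isopropyl group, which places the C8 hydroxyl β (trans to H9).

Step 18
Reactants: 29 4-hydroxybenzoic acid; 30 tert-butyldimethylsilyl chloride
Product: 32 4-[(tert-butyldimethylsilyl)oxy]benzoic acid, via bis-silylated ester 31 (not isolated)
Conditions: 30 (2.2 equiv), imidazole, DMF, rt; then AcOH/THF/H2O, rt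
Reagents that add atoms: tert-butyldimethylsilyl chloride (30), CC(C)(C)[Si](C)(C)Cl
Why: Silylation of both acidic hydroxyls followed by hydrolysis of the labile silyl ester leaves the aryl silyl ether, the standard protection of a hydroxybenzoic acid.

Step 19
Reactants: 28 allylic alcohol; 32 4-[(tert-butyldimethylsilyl)oxy]benzoic acid
Product: 33 protected target (8β-O-[4-(tert-butyldimethylsilyloxy)benzoyl]; 1α-OAc; 10α-OH; 4α-OTIPS)
Conditions: EDC·HCl, DMAP (1.2 equiv), CH2Cl2, 0 °C to rt
Reagents that add atoms: 4-[(tert-butyldimethylsilyl)oxy]benzoic acid (32), OC(=O)c1ccc(O[Si](C)(C)C(C)(C)C)cc1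
Why: Steglich esterification acylates the only free secondary hydroxyl (C8) with retention, the tertiary C10 hydroxyl being unreactive.

Step 20
Reactants: 33 protected target
Product: 34 target, (2S,3R,3aR,4S,8S,8aS)-2-acetoxy-3,8-dihydroxy-6,8a-dimethyl-3-(propan-2-yl)-1,2,3,3a,4,7,8,8a-octahydroazulen-4-yl 4-hydroxybenzoate
Conditions: HF·pyridine, pyridine/THF, 0 °C to rt
Reagents that add atoms: none
Why: Buffered fluoride cleaves the aryl TBS ether and the secondary TIPS ether in one operation and should leave the acetate, the allylic benzoate and the tertiary alcohol untouched.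

**Compound list**

1 | methyl hydrogen (R)-3-methylglutarate, (3R)-5-methoxy-3-methyl-5-oxopentanoic acid | OC(=O)C[C@@H](C)CC(=O)OC | starting material
2 | N,O-dimethylhydroxylamine hydrochloride | CNOC.Cl | starting material
3 | (3S)-5-[methoxy(methyl)amino]-3-methyl-5-oxopentanoic acid | OC(=O)C[C@@H](C)CC(=O)N(C)OC | intermediate
4 | isopropenylmagnesium bromide | CC(=C)[Mg]Br | starting material
5 | (3S)-3,6-dimethyl-5-oxohept-6-enoic acid | OC(=O)C[C@@H](C)CC(=O)C(C)=C | intermediate
6 | (3S)-N-methoxy-N,3,6-trimethyl-5-oxohept-6-enamide | CON(C)C(=O)C[C@@H](C)CC(=O)C(C)=C | intermediate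
7 | (3S,5S)-5-hydroxy-N-methoxy-N,3,6-trimethylhept-6-enamide | CON(C)C(=O)C[C@@H](C)C[C@H](O)C(C)=C | intermediate
8 | triisopropylsilyl trifluoromethanesulfonate | CC(C)[Si](OS(=O)(=O)C(F)(F)F)(C(C)C)C(C)C | starting material
9 | (3S,5S)-N-methoxy-N,3,6-trimethyl-5-[(triisopropylsilyl)oxy]hept-6-enamide | CON(C)C(=O)C[C@@H](C)C[C@H](O[Si](C(C)C)(C(C)C)C(C)C)C(C)=C | intermediate
10 | vinylmagnesium bromide | C=C[Mg]Br | starting material
11 | (5S,7S)-5,8-dimethyl-7-[(triisopropylsilyl)oxy]nona-1,8-dien-3-one | C=CC(=O)C[C@@H](C)C[C@H](O[Si](C(C)C)(C(C)C)C(C)C)C(C)=C | intermediate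
12 | (4S,6S)-3,6-dimethyl-4-[(triisopropylsilyl)oxy]cyclohept-2-en-1-one (silyl ether and C6 methyl trans) | CC1=CC(=O)C[C@@H](C)C[C@@H]1O[Si](C(C)C)(C(C)C)C(C)C | intermediate
13 | 3-(trimethylsilyl)prop-2-yn-1-ol | C[Si](C)(C)C#CCO | starting material
14 | methanesulfonyl chloride | CS(=O)(=O)Cl | starting material
15 | 3-(trimethylsilyl)prop-2-yn-1-yl methanesulfonate | C[Si](C)(C)C#CCOS(C)(=O)=O | intermediate
16 | isopropylmagnesium chloride | CC(C)[Mg]Cl | starting material
17 | trimethyl(4-methylpenta-1,2-dien-3-yl)silane (1-isopropyl-1-(trimethylsilyl)allene) | C=C=C(C(C)C)[Si](C)(C)C | intermediate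
18 | cis-fused vinylsilane ketone: C8 ketone, C1(SiMe3)=C10(i-Pr), 3α-CH3, 9α-H, 4α-OTIPS, 6β-CH3 | C1[C@]2(C)[C@@H](O[Si](C(C)C)(C(C)C)C(C)C)C[C@H](C)CC(=O)[C@@H]2C(C(C)C)=C1[Si](C)(C)C | intermediate
19 | cis-fused cyclopentene ketone: as 18 with H on C1 in place of SiMe3 | C1[C@]2(C)[C@@H](O[Si](C(C)C)(C(C)C)C(C)C)C[C@H](C)CC(=O)[C@@H]2C(C(C)C)=C1 | intermediate
20 | diol ketone: 1α,10α-dihydroxy, 10β-isopropyl, C8 ketone, 4α-OTIPS, 6β-CH3 | O[C@H]1C[C@]2(C)[C@@H](O[Si](C(C)C)(C(C)C)C(C)C)C[C@H](C)CC(=O)[C@@H]2[C@]1(O)C(C)C | intermediate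
21 | 2-methoxypropene | COC(C)=C | starting material
22 | acetonide ketone: 1α,10α-O-isopropylidene acetal of 20 | CC1(C)O[C@H]2C[C@]3(C)[C@@H](O[Si](C(C)C)(C(C)C)C(C)C)C[C@H](C)CC(=O)[C@@H]3[C@]2(O1)C(C)C | intermediate
23 | trimethylsilyl enol ether of 22 (C7=C8, OSiMe3 on C8) | CC1(C)O[C@H]2C[C@]3(C)[C@@H](O[Si](C(C)C)(C(C)C)C(C)C)C[C@H](C)C=C(O[Si](C)(C)C)[C@@H]3[C@]2(O1)C(C)C | intermediate
24 | acetonide enone: C6=C7, C8 ketone, 1α,10α-O-isopropylidene, 4α-OTIPS | CC1(C)O[C@H]2C[C@]3(C)[C@@H](O[Si](C(C)C)(C(C)C)C(C)C)CC(C)=CC(=O)[C@@H]3[C@]2(O1)C(C)C | intermediate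
25 | diol enone: 1α,10α-dihydroxy, C6=C7, C8 ketone, 4α-OTIPS | O[C@H]1C[C@]2(C)[C@@H](O[Si](C(C)C)(C(C)C)C(C)C)CC(C)=CC(=O)[C@@H]2[C@]1(O)C(C)C | intermediate
26 | acetic anhydride | CC(=O)OC(C)=O | starting material
27 | acetate enone: 1α-acetoxy, 10α-hydroxy, C6=C7, C8 ketone, 4α-OTIPS | CC(=O)O[C@H]1C[C@]2(C)[C@@H](O[Si](C(C)C)(C(C)C)C(C)C)CC(C)=CC(=O)[C@@H]2[C@]1(O)C(C)C | intermediate
28 | allylic alcohol: 1α-acetoxy, 8β,10α-dihydroxy, C6=C7, 4α-OTIPS | CC(=O)O[C@H]1C[C@]2(C)[C@@H](O[Si](C(C)C)(C(C)C)C(C)C)CC(C)=C[C@H](O)[C@@H]2[C@]1(O)C(C)C | intermediate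
29 | 4-hydroxybenzoic acid | OC(=O)c1ccc(O)cc1 | starting material
30 | tert-butyldimethylsilyl chloride | CC(C)(C)[Si](C)(C)Cl | starting material
31 | tert-butyldimethylsilyl 4-[(tert-butyldimethylsilyl)oxy]benzoate | CC(C)(C)[Si](C)(C)OC(=O)c1ccc(O[Si](C)(C)C(C)(C)C)cc1 | intermediate
32 | 4-[(tert-butyldimethylsilyl)oxy]benzoic acid | OC(=O)c1ccc(O[Si](C)(C)C(C)(C)C)cc1 | intermediate
33 | protected target: 8β-O-[4-(tert-butyldimethylsilyloxy)benzoyl], 1α-OAc, 10α-OH, 4α-OTIPS | CC(=O)O[C@H]1C[C@]2(C)[C@@H](O[Si](C(C)C)(C(C)C)C(C)C)CC(C)=C[C@H](OC(=O)c3ccc(O[Si](C)(C)C(C)(C)C)cc3)[C@@H]2[C@]1(O)C(C)C | intermediate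
34 | (2S,3R,3aR,4S,8S,8aS)-2-acetoxy-3,8-dihydroxy-6,8a-dimethyl-3-(propan-2-yl)-1,2,3,3a,4,7,8,8a-octahydroazulen-4-yl 4-hydroxybenzoate | CC(=O)O[C@H]1C[C@]2(C)[C@@H](O)CC(C)=C[C@H](OC(=O)c3ccc(O)cc3)[C@@H]2[C@]1(O)C(C)C | target

**Step count and risks**

Total: 20 steps. Longest linear sequence: 17 steps (steps 1–7, 10–17, 19 and 20).

Most likely to fail:

1. Step 10. Attack on the hindered, β,β-disubstituted C3 may be too slow at low temperature, the vinyl cation may lose its silyl group to an alkyne before the enolate closes the ring, and facial control may erode if the mixture has to be warmed. The fallback sets out from 12 and comes back at 19, so it also replaces step 11; it forms the two bonds in separate steps. Enone 12 is treated with tributyl(propa-1,2-dienyl)stannane and tert-butyldimethylsilyl triflate (CH2Cl2, –78 °C), a conjugate propargylation that traps the enolate as the tert-butyldimethylsilyl enol ether F1 (propargyl group β on C3, C8=C9 enol ether). N-Iodosuccinimide with catalytic AgNO3 converts its terminal alkyne into the iodoalkyne F2. Catalytic Ph3PAuCl/AgBF4 in CH2Cl2/MeOH closes C9–C10 by 5-endo-dig carbocyclisation to the vinyl iodide ketone F3 (iodine on C10). Negishi coupling with i-PrZnBr and PdCl2(dppf) then installs the isopropyl group and gives 19.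

2. Step 11. The acid may move the C1=C10 double bond into conjugation with the C8 ketone through enolisation at C9, with loss of the ring-fusion centre, or may start to cleave the silyl ether before desilylation is complete. The fallback sets out from 18 and comes back at 19. Iododesilylation with N-iodosuccinimide in (CF3)2CHOH at 0 °C gives the vinyl iodide F4 (iodine on C1) without a free strong acid. Bu3SnH with catalytic Pd(PPh3)4 in THF then replaces iodine by hydrogen.

3. Step 17. Hydride may add to the C8 carbonyl from the concave β face (poor facial selectivity), which inverts C8. The fallback sets out from 27 and comes back at 33, replacing step 19. The 8α-alcohol F5 formed in the reduction is kept and esterified with acid 32 under Mitsunobu conditions (PPh3, diisopropyl azodicarboxylate, toluene, 0 °C), which inverts C8 and gives 33 directly.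

**Further compounds**

F1 | step 10 | tert-butyldimethylsilyl enol ether of the 3β-propargyl ketone (C8=C9 enol ether, 3α-CH3, 4α-OTIPS, 6β-CH3) | C#CC[C@]1(C)[C@@H](O[Si](C(C)C)(C(C)C)C(C)C)C[C@H](C)CC(O[Si](C)(C)C(C)(C)C)=C1
F2 | step 10 | iodoalkyne derived from F1 | IC#CC[C@]1(C)[C@@H](O[Si](C(C)C)(C(C)C)C(C)C)C[C@H](C)CC(O[Si](C)(C)C(C)(C)C)=C1
F3 | step 10 | cis-fused vinyl iodide ketone (C1H=C10–I, C8 ketone, 4α-OTIPS, 6β-CH3) | C1[C@]2(C)[C@@H](O[Si](C(C)C)(C(C)C)C(C)C)C[C@H](C)CC(=O)[C@@H]2C(I)=C1
F4 | step 11 | cis-fused vinyl iodide ketone (C1(I)=C10(i-Pr), C8 ketone, 4α-OTIPS, 6β-CH3) | C1[C@]2(C)[C@@H](O[Si](C(C)C)(C(C)C)C(C)C)C[C@H](C)CC(=O)[C@@H]2C(C(C)C)=C1I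
F5 | step 17 | 8α-epimer of allylic alcohol 28 | CC(=O)O[C@H]1C[C@]2(C)[C@@H](O[Si](C(C)C)(C(C)C)C(C)C)CC(C)=C[C@@H](O)[C@@H]2[C@]1(O)C(C)C
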